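The numbers in the tables were generated by integration for an exercise, noise included.

| flask | substrate | partner | remark | time |
|---|---|---|---|---|
| Sunday's | 0.050 M (fed, over 15 min) | 1.1 equiv | run made earlier |  |
| Thursday's | 0.075 M (fed, over 15 min) | 1.1 equiv | run made earlier |  |
| flask | 0.10 M (fed, over 15 min) | 1.10 equiv |  | 4.0 h |

- Sunday's (time / h: target / %, side product / %, substrate / %): 0.333: 6.1, 0, 90.6; 0.500: 9.9, 0, 84.6; 0.667: 13.5, 0.5, 76.4; 1.00: 20.3, 1.4, 66.1; 1.50: 27.7, 2.2, 56.5; 2.50: 34.5, 7.1, 40.6; 4.00: 41.2, 13.0, 24.5
- Thursday's (time / h: target / %, side product / %, substrate / %): 0.333: 8.4, 0, 88.6; 0.500: 13.8, 1.5, 79.0; 0.667: 18.5, 1.8, 66.9; 1.00: 26.2, 4.1, 56.3; 1.50: 32.2, 6.5, 44.1; 2.50: 40.9, 10.7, 27.3; 4.00: 48.4, 15.6, 16.1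

(standard deviation of a reading: 1 percentage point)

- percentages count the substrate that a species holds: one side product counts as two
- the reaction counts as stopped when no species that holds the substrate changes by six tenths of a point or more over the second half of the time

- the state of affairs at 4.0 h: stopped, and by what, or still going (all of the substrate has reacted / the partner has run out first / it is still moving)
- target at 4.0 h, in percent of the substrate charged
- side product at 4.0 h, in percent of the substrate charged

- Slowness comes first: Thursday's substrate still fell from 27.3% at 2.50 h to 16.1% at 4.00 h, so the books of the new flask are kept on a reaction that may well be under way at 4.0 h.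
- With 1.10 equiv of partner, substrate is the limiting reagent, and each point of it needs an entry.
- Entry for substrate left: the inverse of the fraction left, less one, divided by c(substrate), reads 61.6 M⁻¹ on Sunday and 69.5 M⁻¹ on Thursday. Their mean, 65.6 M⁻¹, leaves 13.2% in the new flask, so 86.8% is consumed.
- Entry for products: the two runs read 71.8% and 76.3%. Their mean, 74.0%, is the booked share, the part of the consumed substrate standing in target and side product together. The new flask therefore books 64.2%.
- Split: target's part of those books reads 75.8%, giving 48.7% target and 15.5% side product.
- Open entry: 22.6% stands in no measured species.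
- Close: substrate is not gone at 13.2%, and partner taken one to one outlasts it, so this reckoning says still moving.
- The forecast says it is still moving, with 51% target and 18% side product, more side product than this reckoning, on the ground that “The other ~42% goes to the hidden species, which drains slowly to side product, roughly first order at 0.23 per hour”.
- The flask gives it is still moving, with 48.7% target and 18.9% side product, so side product lands above the 15.5% reckoned here.

    2 substrate → homo dimer (k = 1.90 M⁻¹ h⁻¹)
    substrate + partner → target (k = 5.80 M⁻¹ h⁻¹)
    substrate + target → side product (k = 2.50 M⁻¹ h⁻¹)

- The open entry of the flask is the homo dimer, 22.8% at 4.00 h. With 9.55% of substrate left there, the booked share gives 66.9% for target and side product, and the flask holds 67.6%.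
- A neighbour flask with 0.060 M of substrate, at the same equivalents, has 20.3% left at 4.00 h, so the booked share gives 59.0%. That neighbour holds 44.0% target and 13.7% side product, together 57.7%.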